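## Structural features

The target is a (2S)-flavanone: a benzene ring A fused to a dihydropyran-4-one ring C (O1, C2, C3, C4, C4a, C8a), with a 3,4-dihydroxyphenyl ring B on C2. Ring A is a fully differentiated phloroglucinol: a free hydroxyl on C5 that chelates the C4 carbonyl, a methyl ether on C7, a prenyl (3-methylbut-2-en-1-yl) chain on C8 and one hydrogen on C6. C2 is the only stereocentre, so no neighbouring centre can relay to it. It is also fragile, because it is benzylic, carries the ring oxygen and lies β to the ketone: base opens ring C to the 2'-hydroxychalcone and recloses it with loss of configuration. The catechol is sensitive to oxidants and base, and the prenyl alkene to strong acid, electrophiles and hydrogenation, which excludes benzyl-type protection. The real difficulties are therefore the absolute configuration at C2 and the regiochemistry of ring A, that is, which of two ortho oxygens becomes O1 so that the prenyl group ends on C8 and not on C6. The key step uses the fact that in ring C the O1–C2 and C3–C4 bonds flank the two-carbon unit C2–C3, which is the vinyl group of a 3,4-dioxygenated styrene, while C4 and O1 are the formyl carbon and the ortho hydroxyl of a salicylaldehyde.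

## Logic of the disconnections

14 ⇒ 13. No skeletal bond is cut; the three phenolic O–H bonds of 14 become O–Si bonds. The phenols must be masked during ring formation and oxidation, and silyl ethers can be removed without hydrogenation (prenyl) and without strong acid or base (C2). The gain is a non-polar, oxidation-proof intermediate. The demand on the forward step is a desilylation in which no phenoxide or enolate persists, since ring C of 14 opens under base.

13 ⇒ 12 ⇒ 11. The C4 carbonyl is traced back to a C4 carbinol and this to a C4 methyl ether; the bond concerned is C4–O(methyl), not a skeletal bond. Ring C is most easily made with C4 at the alcohol level, as an ether left over from an acetal. The gain is that 11 contains no β-aryloxy ketone, so C2 cannot be lost by ring opening while it is being set. The forward hydrolysis must ionise only C4, which is possible because C4 sits on the trioxygenated ring A, and the oxidation must be neutral. The C4 configuration need not be controlled because it disappears in 13.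

11 ⇒ 5 + 8 + 9. The cuts are C3–C4 and O1–C2, the two ring-C bonds on either side of C2–C3, together with the C4–O bond of the methyl ether, whose methoxy group comes from 9. This is the strategic cut: it separates the ring A half from the ring B half at the point where the only lasting stereocentre is made. The gain is one ring, two skeletal bonds and both stereocentres of 11 in one convergent operation. The demands are heavy: a chiral acid must fix the absolute configuration at C2, only one phenolic oxygen of 5 may be free so that the prenyl group ends on C8, and the acid must spare the prenyl alkene, the aryl silyl ethers and the polymerisable alkene of 8.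

8 ⇒ 7 ⇒ 6. The vinyl C=C bond is cut back to a formyl group and the two O–Si bonds back to the free catechol. The gain is a cheap commercial aldehyde as the source of ring B, C2 and C3. The demand is a methylenation whose base does not attack aryl silyl ethers.

5 ⇒ 4 ⇒ 3 ⇒ 1 + 2. Three bonds are cut in turn: O6–Si, O4–CH3, and the bond between ring carbon C3 and the CH2 of the prenyl group. The reason is that 1 is symmetric, so C3 and C5 are equivalent and the first C–C bond can form at only one kind of position. The gain is that 5 arises in three steps from two commercial compounds. The demand is site selection in every step: carbon against oxygen and single against double alkylation, the para hydroxyl in the methylation, and the unhindered ortho hydroxyl in the silylation. The last choice decides between the 8-prenyl and the 6-prenyl series.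

## Other disconnections considered

Alternative 1: The cut runs through C4a–C8a and C7–C8, opening rings A and C at once and leading to the acyclic (S)-triyne A1. In A1 a 1-methoxy-1,3-diyne conjugated to the C4 ketone is tethered through C3, C2 and O1 to an alkynyl ether that carries the prenyl chain. Heating A1 would start a hexadehydro-Diels–Alder reaction; the resulting C5–C6 aryne would be intercepted by acetic acid at C5, the carbon remote from the methoxy group, to give the acetate A2.
- In its favour: every substituent of ring A is placed by the connectivity of A1, so no phenolic oxygens have to be told apart. This is better than the chosen plan, whose step 3 rests on steric discrimination. C2 would be installed beforehand by established asymmetric carbonyl chemistry, which is also better than relying on a new catalytic step. C4 is already a ketone in A2, so hydrolysis and oxidation are not needed.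
- Against it here: the alkynyl ether of A1 sits on a secondary carbon with β-hydrogens at C3 and is expected to fragment by a retro-ene path below the temperature that a four-atom tether and an unactivated alkynyl ether require. The same oxygen is β to the ketone and can be lost by elimination, which would destroy C2. The methoxydiyne is delicate, and two different deprotections follow.
- Comparison: on structure, A1 is a far more fragile precursor than 5 and 8. On mechanism, A1 needs no catalyst control but a large thermal budget, whereas the chosen plan is ionic, runs cold and depends on a chiral ion pair. On step economy the end-game from A2 is shorter, but the linear assembly of A1 should be clearly longer than the five steps that lead to 5 and 8, and it is not convergent.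

Alternative 2: The cut is the C2–C3 bond; the atoms of ring C are regrouped in the racemic enol acetal A3, a 2-aryl-4-methylene-1,3-benzodioxine. A chiral Lewis acid would ionise the C2–O3 bond of A3, and the enolate carbon so released would add to the aryl oxocarbenium ion, a Petasis–Ferrier rearrangement that gives the silylated flavanone A4, which is identical with 13.
- In its favour: the rearrangement is redox-neutral and arrives directly at the oxidation level of the target, so only desilylation remains. This is two steps better than the chosen plan after the key step. A racemic precursor suffices. On the ring A problem it is the equal of the chosen plan, since A3 needs the same differentiated arene.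
- Against it here: an enantioselective form of this rearrangement is as unprecedented as the chosen key step, so the methodological risk is equal at best. The chiral Lewis acid sits on the enolate, while the prochiral partner is an O-aryl oxocarbenium ion, less stabilised than the O-methyl cation conjugated to ring A in the chosen plan. The acid must ionise C2–O3 and not the C2–O1 bond to the better phenoxide leaving group, and it must not reopen A4 at O1–C2, which would erase C2. A3 is hydrolytically labile, and its preparation needs methylenation of a hindered ester carbonyl next to the C5 silyl ether.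
- Comparison: both plans pass through an aryl-stabilised oxocarbenium ion and set C2 in the ring-forming event. The saving after the key step is offset by a longer and more delicate route to A3, so the overall step count should be similar.

Alternative 3: The cut is O1–C8a; ring C opens to the (1S,3S)-1,3-diol A5, which carries a triflate on C8a. Palladium-catalysed intramolecular aryl C–O coupling of the (S)-benzylic hydroxyl would close ring C and give the flavan-4-ol A6.
- In its favour: both stereocentres of A5 would come from an asymmetric aldol reaction and an anti-selective 1,3-reduction, and the ring-forming reaction type is known. This is a clear advantage over the unprecedented asymmetric step of the chosen plan. A6 needs only oxidation and acidic acetal removal, two steps against three, and the acid is harmless to C2 and to a prenyl group without a free ortho hydroxyl.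
- Against it here: oxidative addition into a triflate flanked by the prenyl group and the benzylic carbinol on an electron-rich ring should be slow. The palladium alkoxide of a secondary benzylic alcohol is prone to β-hydride elimination, and the second hydroxyl and the alkene can bind the metal. Ring A would need three differently treated oxygens, with the triflate on the most hindered, chelated hydroxyl, which is harder than the single silylation of the chosen plan.
- Comparison: reductive elimination retains a C2 configuration made earlier, whereas the chosen plan creates C2 as the ring forms. Convergence is equal, since both join a ring A and a ring B fragment. The aldol, reduction, triflation and protecting-group steps should make the longest linear sequence several steps longer.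

Key step: step 6

Remark on the chemistry: the sense of induction of the chiral acid in step 6 cannot be predicted with confidence, so it is assumed that the catalyst enantiomer leading to (2S) is identified in a first run; 12 is carried on as a mixture of C4 epimers because C4 becomes sp2 in step 8.

## Route

Step 1
Reactants: 1 2,4,6-trihydroxybenzaldehyde; 2 prenyl bromide (1-bromo-3-methylbut-2-ene)
Product: 3 2,4,6-trihydroxy-3-prenylbenzaldehyde
Conditions: DBU (1.0 equiv), THF, 0 °C → rt
Reagents that add atoms: none
Why: C-alkylation of an ambident phloroglucinol phenoxide (a vinylogous enolate) by a soft allylic bromide; C3 and C5 of 1 are equivalent, so only one mono-C-prenyl isomer can form, and one equivalent of 2 limits double alkylation.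

Step 2
Reactants: 3 2,4,6-trihydroxy-3-prenylbenzaldehyde
Product: 4 2,6-dihydroxy-4-methoxy-3-prenylbenzaldehyde
Conditions: MeI (1.0 equiv), K2CO3 (1.0 equiv), acetone, 0 °C → rt
Reagents that add atoms: iodomethane, CI
Why: Williamson O-methylation; the hydroxyl para to the formyl group is the most acidic and is not chelated, so one equivalent of weak base should ionise and alkylate it in preference to the two ortho hydroxyls.

Step 3
Reactants: 4 2,6-dihydroxy-4-methoxy-3-prenylbenzaldehyde
Product: 5 6-(tert-butyldimethylsilyloxy)-2-hydroxy-4-methoxy-3-prenylbenzaldehyde
Conditions: TBSCl (1.05 equiv), imidazole (2.2 equiv), CH2Cl2, 0 °C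
Reagents that add atoms: tert-butyldimethylsilyl chloride, CC(C)(C)[Si](C)(C)Cl
Why: Imidazole-mediated silyl ether formation; the C2 hydroxyl is wedged between the prenyl and formyl groups and should be the stronger hydrogen-bond donor to the carbonyl, whereas the C6 hydroxyl has a free ortho position and should take the bulky silyl group. The regiochemistry of 5 is to be confirmed by NOE and HMBC, since it decides where the prenyl group ends up.

Step 4
Reactants: 6 3,4-dihydroxybenzaldehyde
Product: 7 3,4-bis(tert-butyldimethylsilyloxy)benzaldehyde
Conditions: TBSCl (2.4 equiv), imidazole (5 equiv), DMF, rt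
Reagents that add atoms: tert-butyldimethylsilyl chloride, CC(C)(C)[Si](C)(C)Cl
Why: Standard exhaustive silylation of a catechol; the silyl ethers keep ring B electron-rich, which the styrene needs in step 6, and are removable at the end without touching the prenyl group.

Step 5
Reactants: 7 3,4-bis(tert-butyldimethylsilyloxy)benzaldehyde
Product: 8 3,4-bis(tert-butyldimethylsilyloxy)styrene
Conditions: Ph3PCH3Br (1.3 equiv), NaHMDS (1.25 equiv), THF, 0 °C → rt
Reagents that add atoms: methyltriphenylphosphonium bromide, C[P+](c1ccccc1)(c1ccccc1)c1ccccc1.[Br-]
Why: Wittig methylenation with a non-stabilised ylide; the ylide is formed first with a non-nucleophilic amide base, so the aryl silyl ethers meet no alkoxide.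

Step 6
Reactants: 5 6-(tert-butyldimethylsilyloxy)-2-hydroxy-4-methoxy-3-prenylbenzaldehyde; 9 trimethyl orthoformate; 8 3,4-bis(tert-butyldimethylsilyloxy)styrene
Product: 11 (2S,4S)-5-(tert-butyldimethylsilyloxy)-2-[3,4-bis(tert-butyldimethylsilyloxy)phenyl]-4,7-dimethoxy-8-prenylchromane (2,4-cis), via dimethyl acetal 10 (not isolated)
Conditions: 5, 9 (1.2 equiv), confined chiral imidodiphosphorimidate (IDPi) Brønsted acid (5 mol %), 5 Å MS, CH2Cl2, −20 °C; then 8 (2 equiv, slow addition), −60 °C; Et3N quench at −60 °C; chromatography to the pure cis isomer
Reagents that add atoms: none
Why: Proposed new method: a catalytic enantioselective three-component oxa-[4+2] annulation of a salicylaldehyde, an orthoformate and a styrene, whose closest known relatives are the achiral acid-promoted synthesis of 2,4-cis-4-alkoxy-2-arylchromans from the same three components and confined-acid catalysed additions of alkenes to oxocarbenium ion pairs. Acid-catalysed exchange with 9 turns 5 into acetal 10, and loss of methanol, pushed by the 2-hydroxy, 4-methoxy and 6-silyloxy donors, gives an O-methyl oxocarbenium ion (an O-protonated ortho-quinone methide) tied to the chiral anion by charge and by a hydrogen bond from the phenol. The terminal CH2 of 8 attacks C4 (C3–C4 bond) and the benzylic cation, stabilised by the para silyloxy group, is captured by the phenolic oxygen (O1–C2 bond), so ring C closes by a formal inverse-electron-demand hetero-Diels–Alder reaction, in the stepwise limit an intermolecular addition followed by a 6-exo-trig C–O closure. C4 is fixed by the face of the cation that the anion leaves open, and C2 by closure through a half-chair with aryl and methoxy both pseudo-equatorial while the anion is still paired with the cation, which should give the 2,4-cis isomer and ties the absolute configuration at C2 to the catalyst. The aryl group ends on C2 because only that orientation passes through a benzylic cation, and closure can use only the 2-hydroxyl because O6 is silylated, which places the prenyl group on C8. Chemoselectivity rests on the very easy ionisation of the triply donor-substituted acetal at −60 °C, where protonation of the prenyl alkene and cleavage of aryl silyl ethers should be slow, and on slow addition of 8 to limit its cationic oligomerisation. Any 2,4-trans isomer formed from the same C4 face is the C2 epimer, so the cis isomer is purified here, before C4 is erased.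

Step 7
Reactants: 11 (2S,4S)-5-(tert-butyldimethylsilyloxy)-2-[3,4-bis(tert-butyldimethylsilyloxy)phenyl]-4,7-dimethoxy-8-prenylchromane
Product: 12 (2S,4RS)-5-(tert-butyldimethylsilyloxy)-2-[3,4-bis(tert-butyldimethylsilyloxy)phenyl]-7-methoxy-8-prenylchroman-4-ol (mixture of C4 epimers)
Conditions: PPTS (0.2 equiv), THF–H2O (4:1), 40 °C
Reagents that add atoms: water, O
Why: SN1 hydrolysis of a benzylic methyl ether; C4 is ortho and para to three ring oxygens, so it ionises under very mild acid and the cation is trapped by the large excess of water. C2 is not involved, and the aryl silyl ethers and the prenyl group (which no longer has a free ortho phenol) should tolerate PPTS; both C4 epimers lead to 13.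

Step 8
Reactants: 12 (2S,4RS)-5-(tert-butyldimethylsilyloxy)-2-[3,4-bis(tert-butyldimethylsilyloxy)phenyl]-7-methoxy-8-prenylchroman-4-ol
Product: 13 (S)-5-(tert-butyldimethylsilyloxy)-2-[3,4-bis(tert-butyldimethylsilyloxy)phenyl]-7-methoxy-8-prenylchroman-4-one
Conditions: TPAP (5 mol %), NMO (1.5 equiv), 4 Å MS, CH2Cl2, rt
Reagents that add atoms: none
Why: Ley–Griffith oxidation of a secondary benzylic alcohol to the aryl ketone under neutral conditions, which avoids re-ionisation at C4 and leaves the trisubstituted alkene and the silyl ethers alone. The C4 stereocentre is removed and C2 is untouched, since no base strong enough for β-elimination is present.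

Step 9
Reactants: 13 (S)-5-(tert-butyldimethylsilyloxy)-2-[3,4-bis(tert-butyldimethylsilyloxy)phenyl]-7-methoxy-8-prenylchroman-4-one
Product: 14 (S)-2-(3,4-dihydroxyphenyl)-5-hydroxy-7-methoxy-8-prenylchroman-4-one (CNP0294928.1)
Conditions: TBAF (3.6 equiv), AcOH (4 equiv), THF, 0 °C, argon
Reagents that add atoms: none
Why: Fluoride-mediated cleavage of three aryl silyl ethers; the acetic acid buffer protonates each phenoxide as it forms, so base-induced opening of ring C to the chalcone, which would racemise C2, should be suppressed. Work-up under argon protects the catechol.

## Compound list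

1 | 2,4,6-trihydroxybenzaldehyde | O=Cc1c(O)cc(O)cc1O | starting material
2 | prenyl bromide (1-bromo-3-methylbut-2-ene) | CC(C)=CCBr | starting material
3 | 2,4,6-trihydroxy-3-prenylbenzaldehyde | O=Cc1c(O)cc(O)c(CC=C(C)C)c1O | intermediate
4 | 2,6-dihydroxy-4-methoxy-3-prenylbenzaldehyde | COc1cc(O)c(C=O)c(O)c1CC=C(C)C | intermediate
5 | 6-(tert-butyldimethylsilyloxy)-2-hydroxy-4-methoxy-3-prenylbenzaldehyde | COc1cc(O[Si](C)(C)C(C)(C)C)c(C=O)c(O)c1CC=C(C)C | intermediate
6 | 3,4-dihydroxybenzaldehyde | O=Cc1ccc(O)c(O)c1 | starting material
7 | 3,4-bis(tert-butyldimethylsilyloxy)benzaldehyde | O=Cc1ccc(O[Si](C)(C)C(C)(C)C)c(O[Si](C)(C)C(C)(C)C)c1 | intermediate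
8 | 3,4-bis(tert-butyldimethylsilyloxy)styrene | C=Cc1ccc(O[Si](C)(C)C(C)(C)C)c(O[Si](C)(C)C(C)(C)C)c1 | intermediate
9 | trimethyl orthoformate | COC(OC)OC | starting material
10 | 3-(tert-butyldimethylsilyloxy)-2-(dimethoxymethyl)-5-methoxy-6-prenylphenol (dimethyl acetal of 5, not isolated) | COc1cc(O[Si](C)(C)C(C)(C)C)c(C(OC)OC)c(O)c1CC=C(C)C | intermediate
11 | (2S,4S)-5-(tert-butyldimethylsilyloxy)-2-[3,4-bis(tert-butyldimethylsilyloxy)phenyl]-4,7-dimethoxy-8-prenylchromane | COc1cc(O[Si](C)(C)C(C)(C)C)c2c(c1CC=C(C)C)O[C@H](c1ccc(O[Si](C)(C)C(C)(C)C)c(O[Si](C)(C)C(C)(C)C)c1)C[C@@H]2OC | intermediate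
12 | (2S,4RS)-5-(tert-butyldimethylsilyloxy)-2-[3,4-bis(tert-butyldimethylsilyloxy)phenyl]-7-methoxy-8-prenylchroman-4-ol (C4 epimers) | COc1cc(O[Si](C)(C)C(C)(C)C)c2c(c1CC=C(C)C)O[C@H](c1ccc(O[Si](C)(C)C(C)(C)C)c(O[Si](C)(C)C(C)(C)C)c1)CC2O | intermediate
13 | (S)-5-(tert-butyldimethylsilyloxy)-2-[3,4-bis(tert-butyldimethylsilyloxy)phenyl]-7-methoxy-8-prenylchroman-4-one | COc1cc(O[Si](C)(C)C(C)(C)C)c2c(c1CC=C(C)C)O[C@H](c1ccc(O[Si](C)(C)C(C)(C)C)c(O[Si](C)(C)C(C)(C)C)c1)CC2=O | intermediate
14 | (S)-2-(3,4-dihydroxyphenyl)-5-hydroxy-7-methoxy-8-prenylchroman-4-one | COc1cc(O)c2c(c1CC=C(C)C)O[C@H](c1ccc(O)c(O)c1)CC2=O | target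

## Step count and least certain steps

Total: 9 steps. Longest linear sequence: 7 steps (1, 2, 3, 6, 7, 8, 9).

Step 6 (key step). The most likely failures are three.
- Facial discrimination in the ion pair may be poor, because the tris-silylated partners are bulky and may react outside the confined pocket.
- The C2 configuration may erode through reversible ionisation at C4 and retro-addition if the mixture warms before the quench.
- Styrene 8 may oligomerise cationically, and the 2-hydroxyl may cyclise onto the prenyl alkene.

The fallback gives up asymmetric catalysis for resolution and uses known chemistry. It sets out from 5, 8 and 9. An achiral acid (Sc(OTf)3 or diphenyl phosphate, CH2Cl2, 0 °C), the known three-component mode, should give the racemic 4-methoxyflavan F1 through acetal 10. The conditions of step 7 then give the racemic flavan-4-ol F2, and those of step 8 the racemic flavanone F3. Asymmetric transfer hydrogenation of F3 with a Ru–TsDPEN catalyst and HCO2H/Et3N, a known kinetic resolution of 2-arylchroman-4-ones, is run with the catalyst enantiomer that reduces the (R)-ketone faster. It is taken past half conversion, so that the (R)-ketone ends as the (2R,4R)-flavan-4-ol F4 and the unreacted (S)-ketone is recovered. The fallback returns to the route at 13.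

Step 1. O-alkylation and a second C-alkylation compete with mono-C-prenylation, because the product is as nucleophilic as 1; a low yield and a difficult separation are the likely outcome. The fallback replaces direct C-alkylation by O-alkylation and rearrangement. It sets out from 1 and 2. Selective alkylation of the most acidic, para hydroxyl (K2CO3, acetone, rt) should give 2,6-dihydroxy-4-(prenyloxy)benzaldehyde F5. A clay-promoted 1,3-shift (montmorillonite K10, CH2Cl2, 0 °C) then moves the prenyl group from O4 to the ortho carbon; the two ortho positions are equivalent. The fallback returns to the route at 3.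

Step 3. Silylation may occur at the hindered hydroxyl or at both. A wrong site would go unnoticed into the 6-prenyl series, so this is the step with the most serious consequence before the key step. The fallback lets a sigmatropic shift define the free hydroxyl instead of steric discrimination. It sets out from 1 and returns at 5.
- 4-O-Methylation of 1 (MeI, K2CO3, acetone) should give 2,6-dihydroxy-4-methoxybenzaldehyde F6, which is symmetric.
- Tsuji–Trost etherification of one hydroxyl (tert-butyl 2-methylbut-3-en-2-yl carbonate, Pd(PPh3)4 cat., THF, 0 °C) should give the tertiary allyl ether 2-hydroxy-4-methoxy-6-[(2-methylbut-3-en-2-yl)oxy]benzaldehyde F7.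
- Silylation of the only remaining hydroxyl (TBSCl, imidazole, DMF) should give 2-(tert-butyldimethylsilyloxy)-4-methoxy-6-[(2-methylbut-3-en-2-yl)oxy]benzaldehyde F8.
- Aromatic Claisen rearrangement (toluene, 110 °C) moves the allyl unit to the only free ortho carbon as a prenyl group and frees the adjacent hydroxyl.

This detour also replaces steps 1 and 2 and their selectivity questions, at the cost of one more step.

Step 7. The C4 cation may lose a proton to give the flav-3-ene, or may be intercepted by the electron-rich C6 of a second molecule, instead of being trapped by water. The fallback is oxidative and skips 12. It sets out from 11: DDQ in CH2Cl2–pH 7 buffer at 0 °C should abstract the pseudo-axial C4 hydride, which is activated by three ring oxygens and the ether oxygen, and water then converts the oxocarbenium ion into the ketone with loss of methanol. This is the known oxidative cleavage of electron-rich benzylic methyl ethers. The risk to watch is hydride abstraction at the benzylic-allylic CH2 of the prenyl group. The fallback returns to the route at 13 and makes no new compound.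

## Further compounds

F1 | step 6 | racemic 5-(tert-butyldimethylsilyloxy)-2-[3,4-bis(tert-butyldimethylsilyloxy)phenyl]-4,7-dimethoxy-8-prenylchromane (stereoisomer mixture) | COc1cc(O[Si](C)(C)C(C)(C)C)c2c(c1CC=C(C)C)OC(c1ccc(O[Si](C)(C)C(C)(C)C)c(O[Si](C)(C)C(C)(C)C)c1)CC2OC
F2 | step 6 | racemic 5-(tert-butyldimethylsilyloxy)-2-[3,4-bis(tert-butyldimethylsilyloxy)phenyl]-7-methoxy-8-prenylchroman-4-ol (stereoisomer mixture) | COc1cc(O[Si](C)(C)C(C)(C)C)c2c(c1CC=C(C)C)OC(c1ccc(O[Si](C)(C)C(C)(C)C)c(O[Si](C)(C)C(C)(C)C)c1)CC2O
F3 | step 6 | racemic 5-(tert-butyldimethylsilyloxy)-2-[3,4-bis(tert-butyldimethylsilyloxy)phenyl]-7-methoxy-8-prenylchroman-4-one | COc1cc(O[Si](C)(C)C(C)(C)C)c2c(c1CC=C(C)C)OC(c1ccc(O[Si](C)(C)C(C)(C)C)c(O[Si](C)(C)C(C)(C)C)c1)CC2=O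
F4 | step 6 | (2R,4R)-5-(tert-butyldimethylsilyloxy)-2-[3,4-bis(tert-butyldimethylsilyloxy)phenyl]-7-methoxy-8-prenylchroman-4-ol | COc1cc(O[Si](C)(C)C(C)(C)C)c2c(c1CC=C(C)C)O[C@@H](c1ccc(O[Si](C)(C)C(C)(C)C)c(O[Si](C)(C)C(C)(C)C)c1)C[C@H]2O
F5 | step 1 | 2,6-dihydroxy-4-[(3-methylbut-2-en-1-yl)oxy]benzaldehyde | O=Cc1c(O)cc(OCC=C(C)C)cc1O
F6 | step 3 | 2,6-dihydroxy-4-methoxybenzaldehyde | COc1cc(O)c(C=O)c(O)c1
F7 | step 3 | 2-hydroxy-4-methoxy-6-[(2-methylbut-3-en-2-yl)oxy]benzaldehyde | COc1cc(O)c(C=O)c(OC(C)(C)C=C)c1
F8 | step 3 | 2-(tert-butyldimethylsilyloxy)-4-methoxy-6-[(2-methylbut-3-en-2-yl)oxy]benzaldehyde | COc1cc(O[Si](C)(C)C(C)(C)C)c(C=O)c(OC(C)(C)C=C)c1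
F0 | step 7 | none | none
A1 | alternative 1 | (S)-1-[3,4-bis(methoxymethoxy)phenyl]-7-methoxy-1-[(5-methylhex-4-en-1-yn-1-yl)oxy]hepta-4,6-diyn-3-one | COC#CC#CC(=O)C[C@@H](c1ccc(OCOC)c(OCOC)c1)OC#CCC=C(C)C
A2 | alternative 1 | (S)-5-acetoxy-2-[3,4-bis(methoxymethoxy)phenyl]-7-methoxy-8-prenylchroman-4-one | COc1cc(OC(C)=O)c2c(c1CC=C(C)C)O[C@H](c1ccc(OCOC)c(OCOC)c1)CC2=O
A3 | alternative 2 | racemic 5-(tert-butyldimethylsilyloxy)-2-[3,4-bis(tert-butyldimethylsilyloxy)phenyl]-7-methoxy-4-methylene-8-prenyl-4H-1,3-benzodioxine | C=C1OC(c2ccc(O[Si](C)(C)C(C)(C)C)c(O[Si](C)(C)C(C)(C)C)c2)Oc2c(CC=C(C)C)c(OC)cc(O[Si](C)(C)C(C)(C)C)c21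
A4 | alternative 2 | (S)-5-(tert-butyldimethylsilyloxy)-2-[3,4-bis(tert-butyldimethylsilyloxy)phenyl]-7-methoxy-8-prenylchroman-4-one (identical with 13) | COc1cc(O[Si](C)(C)C(C)(C)C)c2c(c1CC=C(C)C)O[C@H](c1ccc(O[Si](C)(C)C(C)(C)C)c(O[Si](C)(C)C(C)(C)C)c1)CC2=O
A5 | alternative 3 | (1S,3S)-1-[3,4-bis(methoxymethoxy)phenyl]-3-[4-methoxy-6-(methoxymethoxy)-3-prenyl-2-(trifluoromethylsulfonyloxy)phenyl]propane-1,3-diol | COc1cc(OCOC)c(c(OS(=O)(=O)C(F)(F)F)c1CC=C(C)C)[C@@H](O)C[C@H](O)c1ccc(OCOC)c(OCOC)c1
A6 | alternative 3 | (2S,4S)-2-[3,4-bis(methoxymethoxy)phenyl]-7-methoxy-5-(methoxymethoxy)-8-prenylchroman-4-ol | COc1cc(OCOC)c2c(c1CC=C(C)C)O[C@H](c1ccc(OCOC)c(OCOC)c1)C[C@@H]2O
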